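The runs were generated by integration for substances that don't exist.

At early times the epsilon and beta runs look alike: target stands at 22.9% and 22.7% at 0.500 min, then at 3.6% and 2.0% at 1.00 min.

| setting | epsilon | beta | flask |
|---|---|---|---|
| starting material | 0.095 M (fed, over 2.5 s) | 0.14 M (fed, over 2.5 s) | 0.19 M (fed, over 2.5 s) |
| target | 3.8 mM | 3.8 mM | 3.80 mM |
| remark | run made earlier; the fed solution adds 0.25 times the starting volume | run made earlier; the fed solution adds 0.25 times the starting volume | the fed solution adds 0.25 times the starting volume |
| time |  |  | 1.0 h |

| run | time / min | isomer of the product / % | target / % |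
|---|---|---|---|
| epsilon | 0.500 | 13.9 | 22.9 |
| epsilon | 1.00 | 21.0 | 3.6 |
| epsilon | 2.50 | 19.0 | 0 |
| epsilon | 6.00 | 20.9 | 0 |
| epsilon | 15.0 | 18.9 | 0.8 |
| epsilon | 40.0 | 16.8 | 0 |
| beta | 0.500 | 15.0 | 22.7 |
| beta | 1.00 | 18.2 | 2.0 |
| beta | 2.50 | 18.1 | 0 |
| beta | 6.00 | 20.1 | 1.3 |
| beta | 15.0 | 18.6 | 0 |
| beta | 40.0 | 16.0 | 1.8 |

(readings scatter by 1 percentage point)

1. time up to 1.0 h at which isomer of the product stands highest, in min
2. the amount of isomer of the product, in percent of the starting material charged, at that time

- charges are per starting volume, the dose included; the dosed solution carries all of it

*Does the charge change the picture?* Not visibly. From 0.095 M to 0.14 M the readings stay close, with a gap of 2.8 percentage points in isomer of the product at 1.00 min against a scatter of 1 point per reading, so I carry them to the flask at 0.19 M, as a judgement from two runs.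

*With target reading 0% in both runs at 2.50 min, what still moves?* Isomer of the product sinks slowly. Averaged over the two runs, it goes from 20.5% at 6.00 min to 16.4% at 40.0 min. Taking that fall as first order gives 0.00656 min⁻¹, which I call the leak constant, the apparent first-order rate constant for the loss of isomer of the product once target has fallen away. It is a reading and carries the scatter of those readings. Integrated, c(isomer of the product) at a later time is its value at the top times the exponential of minus the leak constant times the time since the top.

*But the means rise by 2 points from 2.50 min to 6.00 min. Doesn't that contradict a leak?* It might, but each reading scatters by 1 point, so I treat the rise as scatter and pool those four readings.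

*Your number?* The pooled readings, run back to 2.50 min with the leak constant, give 19.8%, and I place the top between 1.00 min and 2.50 min.

The forecast gives 20% at 2 min, slightly above my height, and warns that “the time is poorly defined”.

The flask reaches its top of 18.9% at 1.89 min.

    starting material → target (k = 9.01 × 10⁻⁴ s⁻¹)
    starting material + target → 2 target (k = 18.8 M⁻¹ s⁻¹)
    target → over-reaction product (k = 0.0464 s⁻¹)
    target ⇌ isomer of the product (K = 86.0, k = 0.0107 s⁻¹)

The top of the flask stands low because target runs off to over-reaction product: the flask run without that step reaches 101% of isomer of the product, against 18.9%. Started from the top, the leak constant gives 12.9% at 1.0 h, and the flask holds 13.3%. For the neighbouring flask, with the same charges but read at 15 min, it gives 17.3%, and that flask holds 17.5%.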